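## Structural features

The target is a germacranolide: a ten-membered carbocycle (C1–C10) in which an oxygen atom spans C3 and C10, so that O, C3, C2, C1 and C10 form a 3(2H)-furanone cross-conjugated with the Z C4=C5 alkene. An α-methylene-γ-butyrolactone (C11, C12, C13, ring oxygen on C8) is trans-fused along C7–C8, and the neighbouring C6 carries a (2S,3S)-2,3-epoxy-2-methylbutanoate. C6, C7 and C8 are contiguous stereocentres (6S,7R,8S), the quaternary bridgehead C10 (S) lies across the ring from them, and the acyl group holds two more. The fragile groups are the exocyclic enoate (a Michael acceptor that can slip into the ring as a 7(11)-butenolide), the dienone/vinylogous ester, the allylic C6 ester and the side-chain oxirane. The real difficulty is threefold: closing a ten-membered ring that holds one E and one Z trisubstituted alkene, relating C10 to C6–C8 across that ring, and placing the C6 oxygen syn to C8, which a closed allylation transition state does not give directly. The key step uses the fact that the C3 oxygen and C10 are separated only by C2 and C1: a 3-hydroxy 1(10)-epoxide holds a nucleophile and a tertiary electrophilic carbon face to face across the ring, and their union closes the ring O–C3–C2–C1–C10 with the future ketone oxygen already on C1.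

## Logic of the disconnections

**32 ⇒ 30 ⇒ 29.** The C2=C3 double bond and the C1 carbonyl are removed as functional-group changes (32 from 30 through 31, 30 from 29). The vinylogous ester is the most reactive part of 32 and is therefore made last. The forward steps must enolise only toward C2, which the quaternary C10 guarantees, and must spare the enoate and the side-chain oxirane.

**29 ⇒ 28.** The O–C10 bond is cut. This removes the bridge, one ring and the bridgehead stereocentre, and leaves a ten-membered ring fused only to the lactone. The forward step needs the C3 oxygen and the epoxide oxygen on opposite faces (3β-hydroxyl, 1β,10α-epoxide), attack at C10 and not at C1, and no competing oxygen at C6. For that reason 28 already carries the final C6 ester in place of a silyl ether, which also removes two protecting-group steps after the key step.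

**28 ⇒ 27 ⇒ 26.** The C3–H bond and the two C–O bonds of the epoxide are cut. With C3 as a ketone, C4=C5 is an enone and only C1=C10 is nucleophilic toward a peracid; the carbinol is then set by a reagent-controlled reduction. The demands are facial selectivity in the epoxidation, which rests on the ring, and gentle handling of the β,γ-epoxy ketone 27.

**26 ⇒ 21 + 25.** The C6–O bond is cut, not the acyl C–O bond. Ring closure is expected to give the 6α-alcohol, so the ester is formed with inversion. This corrects C6 and attaches the five-carbon acid in one operation, at the price of an SN2 reaction at a hindered allylic carbinol.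

**25 ⇒ 24 ⇒ 23 ⇒ 22.** The acid is taken back to the primary alcohol and the oxirane C–O bonds to the Z alkene. An allylic alcohol allows a catalytic asymmetric epoxidation; the forward steps must keep the Z geometry and use the correct tartrate enantiomer.

**21 ⇒ 19 (through 20).** The C6–C7 bond is cut. Forward, an aldehyde carbon is joined to the γ-carbon of an allyl metal, which closes the carbocycle, regenerates the exocyclic methylene and creates C6 and C7. The chain 19 has a single stereocentre (C8). The step needs high dilution, preference for the aldehyde over the C3 ketone, and attack anti to the chain on C8.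

**19 ⇒ 18.** The C3 and C6 carbonyl groups are folded back into a furan. The furan fixes the Z geometry of C4=C5 and hides both oxygens during the organometallic steps. The forward oxidation must select the furan over the trisubstituted alkene and the allylic bromide.

**18 ⇒ 17 ⇒ 15 + 16.** The C7=C11 bond (metathesis) and the ester C–O bond at C8 are cut, which reduces the lactone to 16 and a secondary allylic alcohol. The metathesis must engage a 1,1-disubstituted acrylate that carries an allylic bromide, and no base may be used because C8–H of 18 is acidic.

**15 ⇒ 14 ⇒ 11 + 12 (through 13).** The C2–C3 bond between the furan and an allylic carbon is cut. The forward alkylation must be SN2 and not SN2′.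

**11 ⇒ 10 ⇒ 7 (through 8 and 9).** The C1–C2 and C10–C14 bonds are cut. Both arise from syn carbometalation of a terminal alkyne followed by trapping, which fixes the E geometry of C1=C10; the vinyl group must stay inert.

**7 ⇒ 6 ⇒ 5 ⇒ 4 ⇒ 1 + 2 (through 3).** The terminal CH2 of the vinyl group (one-carbon homologation of an epoxide) and the C9–C10 bond (acetylide plus epoxide) are cut. The C8 stereocentre is bought with 1 and no bond to it is broken afterwards.

## Other disconnections considered

**Alternative 1:** The cut is again C6–C7, but made by ring contraction. The thirteen-membered cyclic ether A1, in which an oxygen links C6 to C13, would be deprotonated at C6; the carbanion attacks C7 as the O–C13 bond breaks ([2,3]-Wittig rearrangement) and gives the carbocycle A2 with the C6 alkoxide, the C11=C13 methylene and the furanone in place.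
- In its favour: a thirteen-membered ether should close more easily than a ten-membered carbocycle. The five-centre transition state ties the C6/C7 relationship to the geometry of the C7=C11 alkene, so the syn arrangement of the C6 oxygen and C8 could be reached without an inversion. On this point it is better than the chosen plan.
- Against it: a strong base must act next to a furanone that is both a vinylogous ester and a Michael acceptor, and a [1,2]-shift can compete.
- Comparison: both plans form C6–C7 as the last bond of the carbocycle. The chosen plan does so under neutral, metal-mediated conditions and obtains the lactone in the same step, whereas A2 still needs unmasking of the C8 oxygen, oxidation of C12 and lactonisation before acylation. Up to the carbocycle the step counts should be about equal; from A2 to the target several more operations are needed than from 21.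

**Alternative 2:** The ten-membered ring comes from a six-membered one. The potassium alkoxide of the dialkenyl cyclohexenol A3 would undergo an anionic oxy-Cope rearrangement (C8–C9 formed, C1–C6 broken), and the resulting dienone enolate is alkylated at C7 by an α-halo acetate to give A4.
- In its favour: the ring, the E C1=C10 and the Z C4=C5 alkenes and the C3 oxygen are delivered in one operation from a chiral-pool ring. This is the shortest access to the carbocycle and better than the chosen plan on that count. A4 also keeps the 1(10)-alkene and the C3 oxygen, so the same epoxide-opening endgame could be used; on this point the two are equal.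
- Against it: C8 arrives as an unactivated methylene, β to the C6 ketone, and no reliable way is seen to bring the lactone oxygen there. The C6 ketone must still be reduced with control, C7 is set only relative to a remote centre, and the methylene group is missing.
- Comparison: the oxy-Cope is mechanistically well defined, whereas the ring closure of the chosen plan is not fully predictable at C6. The chosen plan, however, delivers C6, C7, C8 and the complete lactone in its ring-forming step, so the advantage of A4 in early step count is likely lost later.

**Alternative 3:** The cut is C5–C6. The iodo aldehyde A5 would be treated with CrCl2 and catalytic NiCl2; the alkenylchromium species adds to the C6 aldehyde (Nozaki–Hiyama–Kishi reaction) and gives A6, one acylation from the target.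
- In its favour: it is highly convergent, the conditions tolerate the furanone and the enoate, and the ring is closed at the latest possible point. In late-stage convergence it is better than the chosen plan.
- Against it: the ring must close on a substrate that already holds the rigid furanone bridge, so the transition state is that of a strained bicycle. The aldehyde sits on the epimerisable C7. C10 must be set in an open-chain precursor by separate asymmetric chemistry and matched with C7 and C8, whereas the chosen plan derives C10 from the ring itself.
- Comparison: both plans close the ring by carbonyl addition at C6 and both leave the C6 configuration to a transition state inside a forming ring; on this they are equal, and an inversion during acylation would serve either. The chosen plan closes an unbridged ring and adds the bridge afterwards, which should be the less strained order.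

Key step: step 19

Remark 1: atoms carry germacrane numbers (C1–C10 ring, C11–C13 lactone carbons, C14 on C10, C15 on C4); α and β refer to the usual flat drawing of the ring with H-7 α.

Remark 2: 2-bromo-3-methylfuran (12) is treated as a catalogue compound; it is otherwise one step from 3-methylfuran and NBS.

Remark 3: the ring closure of step 12 is taken to give the 6α-alcohol, as the chair model for an allyl metal of this geometry predicts; the other outcome is covered under the least certain steps.

Remark 4: the configurations used for 28 and 29 are mutually consistent (C10 inverts from R to S, C1 and C3 are retained), so no stereodescriptor needed correction; the only change is the C6 substituent.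

## Route

Step 1
Reactants: 1 (S)-epichlorohydrin; 2 ethynyltrimethylsilane
Product: 4 (2S)-1-chloro-5-(trimethylsilyl)pent-4-yn-2-ol, via lithium (trimethylsilyl)acetylide 3 (not isolated)
Conditions: n-BuLi, THF, −78 °C; BF3·OEt2; then 1, −78 °C
Reagents that add atoms: none
Why: Lewis-acid-assisted opening of the epoxide at its CH2 terminus by the lithium acetylide (epoxide alkynylation); the stereocentre (later C8) is not involved and the chloride survives at −78 °C.

Step 2
Reactants: 4
Product: 5 (2S)-2-(prop-2-yn-1-yl)oxirane
Conditions: K2CO3, MeOH, 0 °C to rt
Reagents that add atoms: none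
Why: The chlorohydrin closes to the terminal epoxide by intramolecular Williamson displacement at the CH2Cl carbon, so the carbinol configuration is retained, and methanolic carbonate removes the alkynyl silyl group in the same flask. The volatile product is carried on in solution.

Step 3
Reactants: 5
Product: 6 (3S)-hex-1-en-5-yn-3-ol
Conditions: Me3S+ I−, n-BuLi, THF, −10 °C to rt
Reagents that add atoms: trimethylsulfonium iodide, C[S+](C)C.[I-]
Why: Dimethylsulfonium methylide opens the epoxide at the unsubstituted carbon and a second equivalent of ylide induces loss of dimethyl sulfide, the known one-carbon homologation of a terminal epoxide to an allylic alcohol. C8 is untouched and the ylide is not basic enough to deprotonate the alkyne.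

Step 4
Reactants: 6
Product: 7 (3S)-3-(tert-butyldimethylsilyloxy)hex-1-en-5-yne
Conditions: TBSCl, imidazole, DMF, rt
Reagents that add atoms: tert-butyldimethylsilyl chloride, CC(C)(C)[Si](C)(C)Cl
Why: Standard silylation; the silyl ether shields the C8 oxygen from the aluminium and lithium reagents of steps 5 and 7.

Step 5
Reactants: 7
Product: 10 (2E,5S)-5-(tert-butyldimethylsilyloxy)-3-methylhepta-2,6-dien-1-ol, via alkenyldimethylalane 8 (not isolated), via lithium alkenylalanate 9 (not isolated)
Conditions: Me3Al, Cp2ZrCl2 (20 mol %), CH2Cl2, 0 °C to rt; n-BuLi, THF, −78 °C; (CH2O)n, rt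
Reagents that add atoms: trimethylaluminium, C[Al](C)C; paraformaldehyde (as formaldehyde), C=O
Why: Zirconium-catalysed carboalumination (Negishi) adds methyl and aluminium syn across the terminal alkyne with aluminium on the terminal carbon, which fixes the E geometry of the future C1=C10 alkene and installs C14. The butyl alanate then adds to formaldehyde with retention to give the allylic alcohol (C2); the monosubstituted alkene is not carbometalated under these conditions.

Step 6
Reactants: 10
Product: 11 tert-butyl{[(3S,5E)-7-bromo-5-methylhepta-1,5-dien-3-yl]oxy}dimethylsilane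
Conditions: CBr4, PPh3, CH2Cl2, 0 °C
Reagents that add atoms: tetrabromomethane, BrC(Br)(Br)Br
Why: Appel bromination of the primary allylic alcohol under neutral conditions, without allylic transposition or loss of the silyl ether.

Step 7
Reactants: 11; 12 2-bromo-3-methylfuran
Product: 14 tert-butyldimethyl{[(3S,5E)-5-methyl-7-(3-methylfuran-2-yl)hepta-1,5-dien-3-yl]oxy}silane, via (3-methylfuran-2-yl)lithium 13 (not isolated)
Conditions: 12, n-BuLi, THF, −78 °C; then 11, CuI (10 mol %), −78 to 0 °C
Reagents that add atoms: none
Why: Bromine–lithium exchange fixes the metal at C2 of the furan, and the furyllithium displaces the primary allylic bromide (SN2 alkylation of a 2-furyl anion), which forms the C2–C3 bond. Attack at the fully substituted γ-carbon is disfavoured.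

Step 8
Reactants: 14
Product: 15 (3S,5E)-5-methyl-7-(3-methylfuran-2-yl)hepta-1,5-dien-3-ol
Conditions: TBAF, THF, 0 °C to rt
Reagents that add atoms: none
Why: Fluoride cleavage of the silyl ether; the furan and the alkenes are inert.

Step 9
Reactants: 15; 16 2-(bromomethyl)acrylic acid
Product: 17 (3S,5E)-5-methyl-7-(3-methylfuran-2-yl)hepta-1,5-dien-3-yl 2-(bromomethyl)prop-2-enoate
Conditions: DIC, 4-(dimethylamino)pyridine (5 mol %), CH2Cl2, −20 to 0 °C
Reagents that add atoms: none
Why: Carbodiimide (Steglich) esterification takes place at oxygen, so C8 keeps its configuration. Low temperature and a small amount of the pyridine catalyst limit substitution of the allylic bromide.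

Step 10
Reactants: 17
Product: 18 (5S)-3-(bromomethyl)-5-[(2E)-2-methyl-4-(3-methylfuran-2-yl)but-2-en-1-yl]furan-2(5H)-one
Conditions: second-generation Grubbs catalyst (10 mol %), CH2Cl2, 40 °C
Reagents that add atoms: none
Why: Ring-closing metathesis of the acrylate of a secondary allylic alcohol, the standard route to 5-substituted butenolides, here with a 1,1-disubstituted acrylate partner. The trisubstituted alkene and the furan do not take part, ethylene is lost, and no base is present to touch the acidic C8–H.

Step 11
Reactants: 18
Product: 19 (2Z,6E)-8-[(2S)-4-(bromomethyl)-5-oxo-2,5-dihydrofuran-2-yl]-3,7-dimethyl-4-oxoocta-2,6-dienal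
Conditions: NBS (1.0 equiv), NaHCO3, acetone/H2O (9:1), −20 °C
Reagents that add atoms: water, O
Why: Oxidative ring opening of a 2-alkylfuran to the cis-ene-1,4-dicarbonyl compound; the furan is far more nucleophilic than the trisubstituted alkene, so one equivalent of NBS at low temperature should be selective. The Z geometry of C4=C5 is inherited from the ring, with the ketone at C3 and the aldehyde at C6, and the crude product is used at once.

Step 12
Reactants: 19
Product: 21 (1(10)E,4Z)-6α-hydroxy-3-oxogermacra-1(10),4,11(13)-trien-12,8α-olide (6R,7S,8S), via allylindium dibromide 20 (not isolated)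
Conditions: In powder, THF/H2O (3:1), rt, syringe-pump addition (final 2 mM)
Reagents that add atoms: none
Why: Intramolecular Barbier allylation: indium inserts into the allylic C–Br bond and the allyl metal adds through C7 to the aldehyde, regenerating the exocyclic methylene; closure of 2-(alkoxycarbonyl)allyl metals onto aldehydes is an established entry to germacranolides. The aldehyde is more electrophilic than the C3 ketone, and attack on the ketone would need a seven-membered ring containing the E alkene. C6 should add anti to the chain on C8 (trans-lactone), and the chair transition state of an allyl unit whose C8 is locked trans to the CH2–metal carbon places the C6 oxygen anti to C8, which is the 6α-alcohol.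

Step 13
Reactants: 22 angelic acid
Product: 23 (2Z)-2-methylbut-2-en-1-ol
Conditions: LiAlH4, Et2O, 0 °C
Reagents that add atoms: none
Why: Hydride reduction of the carboxylic acid to the primary allylic alcohol; 1,2-reduction is expected for this β-alkyl enoic acid at 0 °C and the Z geometry is not affected.

Step 14
Reactants: 23
Product: 24 [(2R,3S)-2,3-dimethyloxiran-2-yl]methanol
Conditions: Ti(OiPr)4, D-(−)-diisopropyl tartrate, t-BuOOH, 4 Å MS, CH2Cl2, −20 °C
Reagents that add atoms: tert-butyl hydroperoxide, CC(C)(C)OO
Why: Sharpless asymmetric epoxidation; syn oxygen transfer keeps the CH2OH group and the C3 methyl cis. The D-(−)-tartrate is chosen because the L-(+)-ester converts Z allylic alcohols of this pattern (nerol) into the (2S,3R) series, and the 2-methyl group should raise rate and selectivity relative to a simple Z allylic alcohol.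

Step 15
Reactants: 24
Product: 25 (2S,3S)-2,3-dimethyloxirane-2-carboxylic acid
Conditions: RuCl3 (2 mol %), NaIO4, CCl4/MeCN/H2O, rt
Reagents that add atoms: water, O
Why: Oxidation of the primary alcohol to the acid by RuO4 generated in the flask (through the aldehyde hydrate) leaves the oxirane intact. The change of descriptor at C2 from R to S is only a change of substituent priority.

Step 16
Reactants: 21; 25
Product: 26 (1(10)E,4Z)-6β-[(2S,3S)-2,3-dimethyloxirane-2-carbonyloxy]-3-oxogermacra-1(10),4,11(13)-trien-12,8α-olide (6S,7R,8S)
Conditions: PPh3, DIAD, toluene, 0 °C to rt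
Reagents that add atoms: none
Why: Mitsunobu esterification: the activated 6α-hydroxyl is displaced by the carboxylate with inversion, which turns the C6 configuration from step 12 into that of the target and installs the acyl group in one operation. The α-oxygenated acid is acidic enough for the phosphine–azodicarboxylate adduct, and SN2′ capture is disfavoured because the allylic terminus C4 is fully substituted.

Step 17
Reactants: 26
Product: 27 (4Z)-1β,10α-epoxy-6β-[(2S,3S)-2,3-dimethyloxirane-2-carbonyloxy]-3-oxogermacra-4,11(13)-dien-12,8α-olide (1R,10R)
Conditions: mCPBA, NaHCO3, CH2Cl2, 0 °C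
Reagents that add atoms: 3-chloroperbenzoic acid, OOC(=O)c1cccc(Cl)c1
Why: Prilezhaev epoxidation; C1=C10 is the only electron-rich alkene, since C4=C5 is part of an enone and C11=C13 of an enoate. The peracid should approach the outer face of the E alkene in the ring conformer that keeps C14 on the side of the C7 substituent, the sense generally followed by 1(10)-alkenes of germacranolides, which gives the 1β,10α-epoxide with C2 and C9 still trans.

Step 18
Reactants: 27
Product: 28 (4Z)-1β,10α-epoxy-3β-hydroxy-6β-[(2S,3S)-2,3-dimethyloxirane-2-carbonyloxy]germacra-4,11(13)-dien-12,8α-olide (1R,3S,10R)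
Conditions: (R)-2-methyl-CBS-oxazaborolidine [(3aR)-1-methyl-3,3-diphenyltetrahydro-1H,3H-pyrrolo[1,2-c][1,3,2]oxazaborole] (20 mol %), catecholborane, toluene, −78 °C
Reagents that add atoms: none
Why: Corey–Bakshi–Shibata reduction: the α-methyl-substituted alkenyl group acts as the large substituent and the C2 methylene as the small one, so the (R)-oxazaborolidine should give the (3S), that is 3β, carbinol under reagent control. Catecholborane at −78 °C reduces only the ketone, and a buffered work-up allows the epoxy alcohol to be isolated.

Step 19
Reactants: 28
Product: 29 (4Z)-3β,10β-epoxy-1β-hydroxy-6β-[(2S,3S)-2,3-dimethyloxirane-2-carbonyloxy]germacra-4,11(13)-dien-12,8α-olide (1R,3S,10S)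
Conditions: (+)-camphor-10-sulfonic acid (10 mol %), CH2Cl2, 0 °C
Reagents that add atoms: none
Why: Protonation of the 1,10-epoxide oxygen lengthens the C10–O bond, because C10 is tertiary, and the 3β-hydroxyl, held on the opposite face of the ring, attacks C10 from the inside with inversion (R to S) while the epoxide oxygen stays on C1 as the 1β-hydroxyl (retention at C1 and C3). The closest known reaction type is the acid-promoted transannular cyclisation of germacranolide 1,10-epoxides that bear a ring hydroxyl, a case of epoxy-alcohol cyclisation to a tetrahydrofuran. The ring closed is the five-membered ether O–C3–C2–C1–C10, formed by a 5-endo epoxide opening, which is acceptable here because bond making at C10 lags behind C–O bond breaking (loose, cation-like transition state). The only new stereocentre is C10 and the epoxide dictates it: the entering oxygen must come anti to the leaving one, and only the 3β/1β,10α combination lets the C4–C9 chain bridge the new ring on one face. The step needs regioselectivity (C10 and not C1, whose attack would give an oxetane), chemoselectivity over the side-chain oxirane and suppression of proton loss from C9 or C14. The tertiary nature of C10, the electron-poor α-acyl oxirane and the short O3···C10 distance imposed by the Z C4=C5 alkene and the trans-lactone should secure these, and the acylated C6 oxygen cannot compete for C10. A catalytic sulfonic acid in a non-nucleophilic solvent avoids external opening of either oxirane.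

Step 20
Reactants: 29
Product: 30 (4Z)-3β,10β-epoxy-6β-[(2S,3S)-2,3-dimethyloxirane-2-carbonyloxy]-1-oxogermacra-4,11(13)-dien-12,8α-olide (3S,10S)
Conditions: DMP, NaHCO3, CH2Cl2, rt
Reagents that add atoms: none
Why: Dess–Martin oxidation of the secondary alcohol under buffered, non-basic conditions, which spares the enoate, the allylic ether and the side-chain oxirane.

Step 21
Reactants: 30
Product: 32 (4Z)-3,10β-epoxy-6β-[(2S,3S)-2,3-dimethyloxirane-2-carbonyloxy]-1-oxogermacra-2,4,11(13)-trien-12,8α-olide (6S,7R,8S,10S; the target), via trimethylsilyl enol ether 31 (not isolated)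
Conditions: TMSOTf, Et3N, CH2Cl2, −78 to 0 °C; then Pd(OAc)2, MeCN, rt
Reagents that add atoms: none
Why: Saegusa–Ito oxidation: soft enolisation can occur only toward C2 because C10 is quaternary, and the palladium enolate loses the C3 hydrogen to give the C2=C3 bond of the furanone, conjugated with C4=C5. No strong base is used, so the exocyclic enoate and C7 are not disturbed.

## Compound list

1 | (S)-epichlorohydrin | ClC[C@@H]1CO1 | starting material
2 | ethynyltrimethylsilane | C#C[Si](C)(C)C | starting material
3 | lithium (trimethylsilyl)acetylide | [Li]C#C[Si](C)(C)C | intermediate (not isolated)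
4 | (2S)-1-chloro-5-(trimethylsilyl)pent-4-yn-2-ol | ClC[C@@H](O)CC#C[Si](C)(C)C | intermediate
5 | (2S)-2-(prop-2-yn-1-yl)oxirane | C#CC[C@H]1CO1 | intermediate
6 | (3S)-hex-1-en-5-yn-3-ol | C=C[C@@H](O)CC#C | intermediate
7 | (3S)-3-(tert-butyldimethylsilyloxy)hex-1-en-5-yne | C=C[C@@H](O[Si](C)(C)C(C)(C)C)CC#C | intermediate
8 | [(1E,4S)-4-(tert-butyldimethylsilyloxy)-2-methylhexa-1,5-dien-1-yl]dimethylalane | C=C[C@@H](O[Si](C)(C)C(C)(C)C)C/C(C)=C/[Al](C)C | intermediate (not isolated)
9 | lithium butyl[(1E,4S)-4-(tert-butyldimethylsilyloxy)-2-methylhexa-1,5-dien-1-yl]dimethylaluminate | [Li+].C=C[C@@H](O[Si](C)(C)C(C)(C)C)C/C(C)=C/[Al-](C)(C)CCCC | intermediate (not isolated)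
10 | (2E,5S)-5-(tert-butyldimethylsilyloxy)-3-methylhepta-2,6-dien-1-ol | C=C[C@@H](O[Si](C)(C)C(C)(C)C)C/C(C)=C/CO | intermediate
11 | tert-butyl{[(3S,5E)-7-bromo-5-methylhepta-1,5-dien-3-yl]oxy}dimethylsilane | C=C[C@@H](O[Si](C)(C)C(C)(C)C)C/C(C)=C/CBr | intermediate
12 | 2-bromo-3-methylfuran | Cc1ccoc1Br | starting material
13 | (3-methylfuran-2-yl)lithium | Cc1ccoc1[Li] | intermediate (not isolated)
14 | tert-butyldimethyl{[(3S,5E)-5-methyl-7-(3-methylfuran-2-yl)hepta-1,5-dien-3-yl]oxy}silane | C=C[C@@H](O[Si](C)(C)C(C)(C)C)C/C(C)=C/Cc1occc1C | intermediate
15 | (3S,5E)-5-methyl-7-(3-methylfuran-2-yl)hepta-1,5-dien-3-ol | C=C[C@@H](O)C/C(C)=C/Cc1occc1C | intermediate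
16 | 2-(bromomethyl)acrylic acid | C=C(CBr)C(=O)O | starting material
17 | (3S,5E)-5-methyl-7-(3-methylfuran-2-yl)hepta-1,5-dien-3-yl 2-(bromomethyl)prop-2-enoate | C=C[C@@H](OC(=O)C(=C)CBr)C/C(C)=C/Cc1occc1C | intermediate
18 | (5S)-3-(bromomethyl)-5-[(2E)-2-methyl-4-(3-methylfuran-2-yl)but-2-en-1-yl]furan-2(5H)-one | O=C1O[C@@H](C/C(C)=C/Cc2occc2C)C=C1CBr | intermediate
19 | (2Z,6E)-8-[(2S)-4-(bromomethyl)-5-oxo-2,5-dihydrofuran-2-yl]-3,7-dimethyl-4-oxoocta-2,6-dienal | O=C1O[C@@H](C/C(C)=C/CC(=O)/C(C)=C\C=O)C=C1CBr | intermediate
20 | allylindium dibromide derived from 19 (simplest formulation of the organoindium) | O=C1O[C@@H](C/C(C)=C/CC(=O)/C(C)=C\C=O)C=C1C[In](Br)Br | intermediate (not isolated)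
21 | (1(10)E,4Z)-6α-hydroxy-3-oxogermacra-1(10),4,11(13)-trien-12,8α-olide (6R,7S,8S) | C=C1C(=O)O[C@H]2C/C(C)=C/CC(=O)/C(C)=C\[C@@H](O)[C@H]12 | intermediate
22 | angelic acid, (2Z)-2-methylbut-2-enoic acid | C/C=C(/C)C(=O)O | starting material
23 | (2Z)-2-methylbut-2-en-1-ol | C/C=C(/C)CO | intermediate
24 | [(2R,3S)-2,3-dimethyloxiran-2-yl]methanol | OC[C@@]1(C)O[C@H]1C | intermediate
25 | (2S,3S)-2,3-dimethyloxirane-2-carboxylic acid | OC(=O)[C@@]1(C)O[C@H]1C | intermediate
26 | (1(10)E,4Z)-6β-[(2S,3S)-2,3-dimethyloxirane-2-carbonyloxy]-3-oxogermacra-1(10),4,11(13)-trien-12,8α-olide | C=C1C(=O)O[C@H]2C/C(C)=C/CC(=O)/C(C)=C\[C@H](OC(=O)[C@@]3(C)O[C@H]3C)[C@H]12 | intermediate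
27 | (4Z)-1β,10α-epoxy-6β-[(2S,3S)-2,3-dimethyloxirane-2-carbonyloxy]-3-oxogermacra-4,11(13)-dien-12,8α-olide | C=C1C(=O)O[C@H]2C[C@@]3(C)O[C@@H]3CC(=O)/C(C)=C\[C@H](OC(=O)[C@@]4(C)O[C@H]4C)[C@H]12 | intermediate
28 | (4Z)-1β,10α-epoxy-3β-hydroxy-6β-[(2S,3S)-2,3-dimethyloxirane-2-carbonyloxy]germacra-4,11(13)-dien-12,8α-olide | C=C1C(=O)O[C@H]2C[C@@]3(C)O[C@@H]3C[C@H](O)/C(C)=C\[C@H](OC(=O)[C@@]4(C)O[C@H]4C)[C@H]12 | intermediate
29 | (4Z)-3β,10β-epoxy-1β-hydroxy-6β-[(2S,3S)-2,3-dimethyloxirane-2-carbonyloxy]germacra-4,11(13)-dien-12,8α-olide | C=C1C(=O)O[C@H]2C[C@]3(C)O[C@@H](C[C@H]3O)/C(C)=C\[C@H](OC(=O)[C@@]4(C)O[C@H]4C)[C@H]12 | intermediate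
30 | (4Z)-3β,10β-epoxy-6β-[(2S,3S)-2,3-dimethyloxirane-2-carbonyloxy]-1-oxogermacra-4,11(13)-dien-12,8α-olide | C=C1C(=O)O[C@H]2C[C@]3(C)O[C@@H](CC3=O)/C(C)=C\[C@H](OC(=O)[C@@]4(C)O[C@H]4C)[C@H]12 | intermediate
31 | 1-(trimethylsilyloxy)-1-ene (silyl enol ether) of 30 | C=C1C(=O)O[C@H]2C[C@]3(C)O[C@@H](C=C3O[Si](C)(C)C)/C(C)=C\[C@H](OC(=O)[C@@]4(C)O[C@H]4C)[C@H]12 | intermediate (not isolated)
32 | (4Z)-3,10β-epoxy-6β-[(2S,3S)-2,3-dimethyloxirane-2-carbonyloxy]-1-oxogermacra-2,4,11(13)-trien-12,8α-olide | C=C1C(=O)O[C@H]2C[C@]3(C)OC(=CC3=O)/C(C)=C\[C@H](OC(=O)[C@@]3(C)O[C@H]3C)[C@H]12 | target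

## Step count and least certain steps

Total: 21 steps. Longest linear sequence: 18 steps (steps 1–12 and 16–21, from 1 to 32); steps 13–15 are a three-step branch to 25.

**Step 19 (key step).** Capture of the developing C10 cation by the C3 hydroxyl may be outrun by proton loss from C9 or C14 (giving allylic alcohols) or by a hydride shift to a C1 ketone, if the ring does not hold O3 behind C10. This depends on the conformer population of 28, which is not known. Fallback: the ether is made from the alkene instead of the epoxide. Starting from 26, reduction as in step 18 gives the 3β-hydroxy 1(10)-ene F1. Hg(OCOCF3)2 in CH2Cl2 forms a mercurinium ion on the outer face of C1=C10, which the hydroxyl opens at C10 from the inside to give the organomercury trifluoroacetate F2. Oxidative demercuration (NaBH4, O2, DMF) gives 29 together with its 1α-hydroxy epimer F3; both are oxidised as in step 20, so the route is rejoined at 30.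

**Step 12.** The most likely problem is poor or reversed facial selectivity at the aldehyde carbon, because the closed transition state has to fit inside the forming ten-membered ring; inversion in step 16 would then give the wrong ester from the 6β-alcohol. Fallback: each epimer is taken to 26 by the esterification that suits it. The 6β-hydroxy epimer F4, formed from 19 and separated, is acylated with 25 with retention (DIC, 4-(dimethylamino)pyridine, CH2Cl2) and gives 26 directly.

**Step 16.** Elimination toward C7 or ionisation of the activated allylic oxygen (loss of stereospecificity) may compete with SN2 displacement by the hindered carboxylate. Fallback: inversion and acylation are separated. Starting from 21, a Mitsunobu reaction with the small and more acidic chloroacetic acid gives the 6β-chloroacetate F5. Thiourea and NaHCO3 in EtOH remove the chloroacetyl group to give the 6β-hydroxy compound F4, which is esterified with 25 by DIC and 4-(dimethylamino)pyridine, and the route is rejoined at 26.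

**Step 17.** The peracid may attack the wrong face of C1=C10, since the exposed face is set by the ring conformer and not by the reagent; the resulting 1α,10β-epoxide cannot close the bridge. Fallback: the oxygen is delivered from the face opposite to the electrophile. Starting from 26, NBS in aqueous THF should give the 1α-bromo-10α-hydroxy compound F6 (bromonium ion on the exposed face, water attacking C10 from the inner face). DBU then closes the oxirane by displacing bromide at C1, which places the oxygen on the face the peracid does not reach and returns to the route at 27.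

**Step 21.** The silyl triflate may open the side-chain oxirane or the allylic C3–O bond before enolisation is complete, and the palladium-mediated dehydrogenation may stall. Fallback: direct dehydrogenation of 30 with IBX (2-iodoxybenzoic acid) in DMSO at 65 °C, which needs neither silylation nor palladium and gives 32.

## Further compounds

F1 | step 19 | (1(10)E,4Z)-3β-hydroxy-6β-[(2S,3S)-2,3-dimethyloxirane-2-carbonyloxy]germacra-1(10),4,11(13)-trien-12,8α-olide | C=C1C(=O)O[C@H]2C/C(C)=C/C[C@H](O)/C(C)=C\[C@H](OC(=O)[C@@]3(C)O[C@H]3C)[C@H]12
F2 | step 19 | 1β-(trifluoroacetoxymercurio) derivative of the 3β,10β-epoxy ether (mercury in place of the C1 hydroxyl of 29) | C=C1C(=O)O[C@H]2C[C@]3(C)O[C@@H](C[C@H]3[Hg]OC(=O)C(F)(F)F)/C(C)=C\[C@H](OC(=O)[C@@]4(C)O[C@H]4C)[C@H]12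
F3 | step 19 | 1α-hydroxy epimer of 29 | C=C1C(=O)O[C@H]2C[C@]3(C)O[C@@H](C[C@@H]3O)/C(C)=C\[C@H](OC(=O)[C@@]4(C)O[C@H]4C)[C@H]12
F4 | step 12 | (1(10)E,4Z)-6β-hydroxy-3-oxogermacra-1(10),4,11(13)-trien-12,8α-olide (6-epimer of 21) | C=C1C(=O)O[C@H]2C/C(C)=C/CC(=O)/C(C)=C\[C@H](O)[C@H]12
F5 | step 16 | (1(10)E,4Z)-6β-(chloroacetoxy)-3-oxogermacra-1(10),4,11(13)-trien-12,8α-olide | C=C1C(=O)O[C@H]2C/C(C)=C/CC(=O)/C(C)=C\[C@H](OC(=O)CCl)[C@H]12
F6 | step 17 | (4Z)-1α-bromo-10α-hydroxy-6β-[(2S,3S)-2,3-dimethyloxirane-2-carbonyloxy]-3-oxogermacra-4,11(13)-dien-12,8α-olide | C=C1C(=O)O[C@H]2C[C@@](C)(O)[C@@H](Br)CC(=O)/C(C)=C\[C@H](OC(=O)[C@@]3(C)O[C@H]3C)[C@H]12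
F0 | step 21 | none | none
A1 | alternative 1 | thirteen-membered cyclic ether (oxygen between C6 and C13) with the furanone bridge, C8 p-methoxybenzyl ether and C12 silyl ether | COc1ccc(CO[C@H]2C[C@]3(C)OC(=CC3=O)/C(C)=C\COC/C(CO[Si](C)(C)C(C)(C)C)=C\2)cc1
A2 | alternative 1 | furanone-bridged ten-membered carbocycle with C6 hydroxyl and C7 2-(silyloxymethyl)vinyl branch | COc1ccc(CO[C@H]2C[C@]3(C)OC(=CC3=O)/C(C)=C\[C@H](O)[C@@H]2C(=C)CO[Si](C)(C)C(C)(C)C)cc1
A3 | alternative 2 | 1-ethenyl-3-methyl-6-(prop-1-en-2-yl)-4-(tert-butyldimethylsilyloxy)cyclohex-2-en-1-ol (alkenyl groups drawn trans) | C=C(C)[C@@H]1C[C@H](O[Si](C)(C)C(C)(C)C)C(C)=C[C@@]1(O)C=C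
A4 | alternative 2 | (2Z,7E)-cyclodeca-2,7-dienone with C7 methoxycarbonylmethyl chain and C3 silyl ether | COC(=O)C[C@@H]1CC/C(C)=C/C[C@H](O[Si](C)(C)C(C)(C)C)/C(C)=C\C1=O
A5 | alternative 3 | open-chain furanone carrying the Z alkenyl iodide at C5 and the C6 aldehyde on the methylene lactone | C=C1C(=O)O[C@@H](C[C@]2(C)OC(=CC2=O)/C(C)=C\I)[C@@H]1C=O
A6 | alternative 3 | 6-hydroxy furanone-bridged germacranolide (target alcohol) | C=C1C(=O)O[C@H]2C[C@]3(C)OC(=CC3=O)/C(C)=C\[C@H](O)[C@H]12
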